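## Retrosynthetic overview

1. Target 14 ⇐ hexa-O-benzyl dimer 13 by global hydrogenolysis. Ring C of the upper flavan is the last ring formed, by closure of the ring A phenol onto the ketone of 10 and cis-selective oxocarbenium reduction (sets C2).
2. Key disconnection: the interflavan C4–C8 bond of 10 ⇐ boron homoenolate 6 (nucleophilic β-carbon of a ketone) + 8-bromo-epicatechin ether 9, by stereospecific Suzuki–Miyaura coupling (sets C4).
3. 6 ⇐ chalcone 4 by copper-catalysed asymmetric conjugate borylation; 4 ⇐ aldehyde 2 + ketone 3 (Claisen–Schmidt).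
4. 9 ⇐ (−)-epicatechin 7 by tetra-O-benzylation and C8 bromination; the three rings and both stereocentres of the lower unit are bought intact.

Assumption: the ferrocenyl ligand enantiomer named in step 3 is taken to give the 3R boronate and the coupling in step 6 to go with inversion at carbon; if either sense proves opposite, the mirror-image ligand in step 3 corrects C4 with no other change.

## Route

Step 1
Reactants: 1 4-(benzyloxy)-2-hydroxybenzaldehyde
Product: 2 4-(benzyloxy)-2-(methoxymethoxy)benzaldehyde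
Conditions: MOMCl (1.5 equiv), K2CO3 (3 equiv), acetone, 0 °C to 40 °C
Reagents that add atoms: chloromethyl methyl ether (MOMCl), COCCl
Why: Williamson-type O-alkylation of the phenoxide gives a MOM acetal that survives the base, copper and palladium steps and can later be removed by acid without touching benzyl ethers, so that only this phenol is free for ring closure in step 7.

Step 2
Reactants: 2 4-(benzyloxy)-2-(methoxymethoxy)benzaldehyde; 3 4'-(benzyloxy)acetophenone
Product: 4 (E)-3-[4-(benzyloxy)-2-(methoxymethoxy)phenyl]-1-[4-(benzyloxy)phenyl]prop-2-en-1-one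
Conditions: KOH (3 equiv), EtOH/THF (2:1), rt, 16 h
Reagents that add atoms: none
Why: Claisen–Schmidt condensation (aldol addition then E1cB dehydration) of a methyl ketone with a non-enolisable aldehyde gives the thermodynamically favoured E-chalcone.

Step 3
Reactants: 4 (E)-3-[4-(benzyloxy)-2-(methoxymethoxy)phenyl]-1-[4-(benzyloxy)phenyl]prop-2-en-1-one
Product: 6 potassium [(1R)-1-[4-(benzyloxy)-2-(methoxymethoxy)phenyl]-3-[4-(benzyloxy)phenyl]-3-oxopropyl]trifluoroborate, via pinacol boronate 5 (not isolated)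
Conditions: B2pin2 (1.1 equiv), CuCl (3 mol %), NaOtBu (6 mol %), (S)-1-[(R)-2-(diphenylphosphino)ferrocenyl]ethyldicyclohexylphosphine (3 mol %), MeOH (2 equiv), THF, rt; then KHF2 (4.5 M aq, 4 equiv), MeOH, rt
Reagents that add atoms: bis(pinacolato)diboron (B2pin2), CC1(C)OB(B2OC(C)(C)C(C)(C)O2)OC1(C)C; potassium hydrogen difluoride (KHF2), F.[F-].[K+]
Why: Copper-catalysed asymmetric conjugate borylation of an acyclic enone, in which the chiral phosphine–Cu–Bpin species adds to one face of the β-carbon and MeOH protonates the copper enolate, sets the boron-bearing stereocentre (3R), and KHF2 exchange gives the bench-stable trifluoroborate homoenolate.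

Step 4
Reactants: 7 (−)-epicatechin
Product: 8 (2R,3R)-5,7-bis(benzyloxy)-2-[3,4-bis(benzyloxy)phenyl]chroman-3-ol
Conditions: BnBr (4.2 equiv), K2CO3 (4.5 equiv), DMF, 0 °C to rt
Reagents that add atoms: benzyl bromide, BrCc1ccccc1
Why: Williamson etherification under carbonate alkylates the four phenols and leaves the much less acidic secondary 3-OH free, without touching C2 or C3.

Step 5
Reactants: 8 (2R,3R)-5,7-bis(benzyloxy)-2-[3,4-bis(benzyloxy)phenyl]chroman-3-ol
Product: 9 (2R,3R)-5,7-bis(benzyloxy)-2-[3,4-bis(benzyloxy)phenyl]-8-bromochroman-3-ol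
Conditions: NBS (1.0 equiv), CH2Cl2, −78 °C to rt
Reagents that add atoms: N-bromosuccinimide, O=C1CCC(=O)N1Br
Why: Electrophilic aromatic bromination of the phloroglucinol-type ring A of benzylated flavan-3-ols goes selectively at C8, the more nucleophilic of the two free positions.

Step 6
Reactants: 6 potassium [(1R)-1-[4-(benzyloxy)-2-(methoxymethoxy)phenyl]-3-[4-(benzyloxy)phenyl]-3-oxopropyl]trifluoroborate; 9 (2R,3R)-5,7-bis(benzyloxy)-2-[3,4-bis(benzyloxy)phenyl]-8-bromochroman-3-ol
Product: 10 (3S)-3-[4-(benzyloxy)-2-(methoxymethoxy)phenyl]-1-[4-(benzyloxy)phenyl]-3-[(2R,3R)-5,7-bis(benzyloxy)-2-[3,4-bis(benzyloxy)phenyl]-3-hydroxychroman-8-yl]propan-1-one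
Conditions: Pd(OAc)2 (10 mol %), XPhos (2-dicyclohexylphosphino-2',4',6'-triisopropylbiphenyl, 20 mol %), K2CO3 (3 equiv), cyclopentyl methyl ether/H2O (7:1), 95 °C, 24 h, 6 in 1.5-fold excess
Reagents that add atoms: none
Why: Proposed new method: a stereospecific Suzuki–Miyaura coupling in which the homoenolate 6 delivers its nucleophilic β-carbon to the aryl–palladium bromide formed from 9 by oxidative addition to zerovalent palladium; the ketone oxygen binds boron so that transmetalation runs through an open SE2 transition state with inversion (3R to 3S), the resulting five-membered C,O-chelated alkyl–palladium resists β-hydride elimination, and the bulky biaryl phosphine drives reductive elimination to the hindered diarylmethine; the closest known reactions are the invertive couplings of secondary β-trifluoroborato amides and β-boryl esters with aryl halides and the stereospecific couplings of secondary benzylic boronates.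

Step 7
Reactants: 10 (3S)-3-[4-(benzyloxy)-2-(methoxymethoxy)phenyl]-1-[4-(benzyloxy)phenyl]-3-[(2R,3R)-5,7-bis(benzyloxy)-2-[3,4-bis(benzyloxy)phenyl]-3-hydroxychroman-8-yl]propan-1-one
Product: 13 (2R,3R)-5,7-bis(benzyloxy)-8-[(2S,4S)-7-(benzyloxy)-2-[4-(benzyloxy)phenyl]chroman-4-yl]-2-[3,4-bis(benzyloxy)phenyl]chroman-3-ol, via free phenol ketone 11 (not isolated), via cyclic hemiketal 12 (not isolated)
Conditions: 3 M HCl aq/THF (1:4), 45 °C; then Et3SiH (3 equiv), BF3·OEt2 (2 equiv), CH2Cl2, −78 °C to −30 °C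
Reagents that add atoms: none
Why: Acid hydrolysis of the MOM acetal frees the only phenol in the molecule, which closes onto the aryl ketone as a six-membered hemiketal, and ionic hydrogenation of this lactol (Et3SiH/BF3·OEt2 via the 2-aryl oxocarbenium ion) delivers hydride to C2 from the face opposite the pseudoaxial C4 aryl group, setting C2 as S in the 2,4-cis relationship.

Step 8
Reactants: 13 (2R,3R)-5,7-bis(benzyloxy)-8-[(2S,4S)-7-(benzyloxy)-2-[4-(benzyloxy)phenyl]chroman-4-yl]-2-[3,4-bis(benzyloxy)phenyl]chroman-3-ol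
Product: 14 (2R,3R)-2-(3,4-dihydroxyphenyl)-8-[(2S,4S)-7-hydroxy-2-(4-hydroxyphenyl)chroman-4-yl]chromane-3,5,7-triol (CNP0298337.1)
Conditions: H2 (1 atm), Pd(OH)2/C, THF/MeOH (1:1), rt
Reagents that add atoms: none
Why: Catalytic hydrogenolysis removes the six benzyl ethers under neutral conditions that leave the flavan C2–O bonds, the interflavan bond and all four stereocentres untouched, as in standard proanthocyanidin deprotections.

## Compound list

1 | 4-(benzyloxy)-2-hydroxybenzaldehyde | O=Cc1ccc(OCc2ccccc2)cc1O | starting material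
2 | 4-(benzyloxy)-2-(methoxymethoxy)benzaldehyde | O=Cc1ccc(OCc2ccccc2)cc1OCOC | intermediate
3 | 4'-(benzyloxy)acetophenone | CC(=O)c1ccc(OCc2ccccc2)cc1 | starting material
4 | (E)-3-[4-(benzyloxy)-2-(methoxymethoxy)phenyl]-1-[4-(benzyloxy)phenyl]prop-2-en-1-one | O=C(/C=C/c1ccc(OCc2ccccc2)cc1OCOC)c1ccc(OCc2ccccc2)cc1 | intermediate
5 | (3R)-3-[4-(benzyloxy)-2-(methoxymethoxy)phenyl]-1-[4-(benzyloxy)phenyl]-3-(4,4,5,5-tetramethyl-1,3,2-dioxaborolan-2-yl)propan-1-one (not isolated) | O=C(C[C@@H](B1OC(C)(C)C(C)(C)O1)c1ccc(OCc2ccccc2)cc1OCOC)c1ccc(OCc2ccccc2)cc1 | intermediate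
6 | potassium [(1R)-1-[4-(benzyloxy)-2-(methoxymethoxy)phenyl]-3-[4-(benzyloxy)phenyl]-3-oxopropyl]trifluoroborate | O=C(C[C@@H]([B-](F)(F)F)c1ccc(OCc2ccccc2)cc1OCOC)c1ccc(OCc2ccccc2)cc1.[K+] | intermediate
7 | (−)-epicatechin, (2R,3R)-2-(3,4-dihydroxyphenyl)chromane-3,5,7-triol | Oc1cc(O)c2c(c1)O[C@H](c1ccc(O)c(O)c1)[C@H](O)C2 | starting material
8 | (2R,3R)-5,7-bis(benzyloxy)-2-[3,4-bis(benzyloxy)phenyl]chroman-3-ol | O(Cc1ccccc1)c1cc(OCc2ccccc2)c2c(c1)O[C@H](c1ccc(OCc3ccccc3)c(OCc3ccccc3)c1)[C@H](O)C2 | intermediate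
9 | (2R,3R)-5,7-bis(benzyloxy)-2-[3,4-bis(benzyloxy)phenyl]-8-bromochroman-3-ol | O(Cc1ccccc1)c1cc(OCc2ccccc2)c2c(c1Br)O[C@H](c1ccc(OCc3ccccc3)c(OCc3ccccc3)c1)[C@H](O)C2 | intermediate
10 | (3S)-3-[4-(benzyloxy)-2-(methoxymethoxy)phenyl]-1-[4-(benzyloxy)phenyl]-3-[(2R,3R)-5,7-bis(benzyloxy)-2-[3,4-bis(benzyloxy)phenyl]-3-hydroxychroman-8-yl]propan-1-one | O=C(C[C@H](c1c(OCc2ccccc2)cc(OCc2ccccc2)c2c1O[C@H](c1ccc(OCc3ccccc3)c(OCc3ccccc3)c1)[C@H](O)C2)c1ccc(OCc2ccccc2)cc1OCOC)c1ccc(OCc2ccccc2)cc1 | intermediate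
11 | (3S)-3-[4-(benzyloxy)-2-hydroxyphenyl]-1-[4-(benzyloxy)phenyl]-3-[(2R,3R)-5,7-bis(benzyloxy)-2-[3,4-bis(benzyloxy)phenyl]-3-hydroxychroman-8-yl]propan-1-one (not isolated) | O=C(C[C@H](c1c(OCc2ccccc2)cc(OCc2ccccc2)c2c1O[C@H](c1ccc(OCc3ccccc3)c(OCc3ccccc3)c1)[C@H](O)C2)c1ccc(OCc2ccccc2)cc1O)c1ccc(OCc2ccccc2)cc1 | intermediate
12 | (4S)-7-(benzyloxy)-2-[4-(benzyloxy)phenyl]-4-[(2R,3R)-5,7-bis(benzyloxy)-2-[3,4-bis(benzyloxy)phenyl]-3-hydroxychroman-8-yl]chroman-2-ol, both C2 epimers (not isolated) | OC1(c2ccc(OCc3ccccc3)cc2)C[C@H](c2c(OCc3ccccc3)cc(OCc3ccccc3)c3c2O[C@H](c2ccc(OCc4ccccc4)c(OCc4ccccc4)c2)[C@H](O)C3)c2ccc(OCc3ccccc3)cc2O1 | intermediate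
13 | (2R,3R)-5,7-bis(benzyloxy)-8-[(2S,4S)-7-(benzyloxy)-2-[4-(benzyloxy)phenyl]chroman-4-yl]-2-[3,4-bis(benzyloxy)phenyl]chroman-3-ol | O(Cc1ccccc1)c1ccc([C@@H]2C[C@H](c3c(OCc4ccccc4)cc(OCc4ccccc4)c4c3O[C@H](c3ccc(OCc5ccccc5)c(OCc5ccccc5)c3)[C@H](O)C4)c3ccc(OCc4ccccc4)cc3O2)cc1 | intermediate
14 | (2R,3R)-2-(3,4-dihydroxyphenyl)-8-[(2S,4S)-7-hydroxy-2-(4-hydroxyphenyl)chroman-4-yl]chromane-3,5,7-triol | Oc1ccc([C@@H]2C[C@H](c3c(O)cc(O)c4c3O[C@H](c3ccc(O)c(O)c3)[C@H](O)C4)c3ccc(O)cc3O2)cc1 | target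

## Step count

Total steps: 8. Longest linear sequence: 6 (steps 1, 2, 3, 6, 7, 8). The epicatechin branch (steps 4 and 5) joins at step 6.

## Steps most likely to fail, with fallbacks

**Step 6 (key coupling).** Both partners are hindered, so transmetalation may lose to protodeboronation or to β-hydride elimination back to chalcone 4, and the ketone may bind boron too weakly for clean inversion. Because 9 is enantiopure, any loss of fidelity shows up as the separable C3 epimer of 10.

The fallback sets out from aldehyde 2 and comes back to the route at ketone 10. It uses an amide, whose stronger carbonyl donor follows the best precedent for invertive, elimination-free coupling, and adds the ring B aryl ketone afterwards. Horner–Wadsworth–Emmons olefination of 2 with diethyl [2-[methoxy(methyl)amino]-2-oxoethyl]phosphonate (NaH, THF) gives the (E)-Weinreb cinnamamide F1. Copper-catalysed asymmetric borylation as in step 3 gives the (3R)-pinacol boronate amide F2, and KHF2 turns it into the potassium trifluoroborate amide F3. F3 is coupled with bromide 9 under Pd(OAc)2/XPhos/K2CO3 to give the coupled (3S)-Weinreb amide F4. Commercial 4-(benzyloxy)phenylmagnesium bromide (3 equiv, THF, 0 °C; one equivalent is used up by the free 3-OH) converts F4 into 10.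

**Step 7 (ring closure and C2 reduction).** The hydride delivery may give a poor cis/trans ratio at C2, and the newly formed benzylic ether may be over-reduced or the interflavan bond cleaved by the acid.

The fallback sets out from 10 and comes back at target 14. The MOM group is removed with 3 M HCl aq/THF as before and the hemiketal is dehydrated (camphorsulfonic acid cat., toluene, MgSO4, 60 °C) to the 4H-flavene F5. Hydrogenation (H2, Pd/C with Pd(OH)2/C, EtOAc/MeOH) adds hydrogen to the C2=C3 enol ether from the face opposite the C4 aryl group, giving the 2,4-cis flavan, and removes the six benzyl groups in the same operation. C2 is then set by heterogeneous syn-hydrogenation rather than by ionic hydride delivery.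

**Step 3 (asymmetric borylation).** The ortho-alkoxy β-aryl group may lower the enantioselectivity, and the facial sense of the ligand is assumed.

The fallback sets out from chalcone 4 and comes back at trifluoroborate 6. Borylation with an achiral catalyst (CuCl, NaOtBu, bis[2-(diphenylphosphino)phenyl] ether, B2pin2, MeOH, THF) gives the racemic pinacol boronate ketone F6. F6 is resolved by preparative chromatography on a chiral stationary phase, and the 3R enantiomer, here isolated as compound 5, is treated with KHF2 to give 6.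

Further compounds
F1 | step 6 | (E)-3-[4-(benzyloxy)-2-(methoxymethoxy)phenyl]-N-methoxy-N-methylprop-2-enamide | CON(C)C(=O)/C=C/c1ccc(OCc2ccccc2)cc1OCOC
F2 | step 6 | (3R)-3-[4-(benzyloxy)-2-(methoxymethoxy)phenyl]-N-methoxy-N-methyl-3-(4,4,5,5-tetramethyl-1,3,2-dioxaborolan-2-yl)propanamide | CON(C)C(=O)C[C@@H](B1OC(C)(C)C(C)(C)O1)c1ccc(OCc2ccccc2)cc1OCOC
F3 | step 6 | potassium [(1R)-1-[4-(benzyloxy)-2-(methoxymethoxy)phenyl]-3-[methoxy(methyl)amino]-3-oxopropyl]trifluoroborate | CON(C)C(=O)C[C@@H]([B-](F)(F)F)c1ccc(OCc2ccccc2)cc1OCOC.[K+]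
F4 | step 6 | (3S)-3-[4-(benzyloxy)-2-(methoxymethoxy)phenyl]-3-[(2R,3R)-5,7-bis(benzyloxy)-2-[3,4-bis(benzyloxy)phenyl]-3-hydroxychroman-8-yl]-N-methoxy-N-methylpropanamide | CON(C)C(=O)C[C@H](c1c(OCc2ccccc2)cc(OCc2ccccc2)c2c1O[C@H](c1ccc(OCc3ccccc3)c(OCc3ccccc3)c1)[C@H](O)C2)c1ccc(OCc2ccccc2)cc1OCOC
F5 | step 7 | (2R,3R)-5,7-bis(benzyloxy)-8-[(4S)-7-(benzyloxy)-2-[4-(benzyloxy)phenyl]-4H-chromen-4-yl]-2-[3,4-bis(benzyloxy)phenyl]chroman-3-ol | O(Cc1ccccc1)c1ccc(C2=C[C@H](c3c(OCc4ccccc4)cc(OCc4ccccc4)c4c3O[C@H](c3ccc(OCc5ccccc5)c(OCc5ccccc5)c3)[C@H](O)C4)c3ccc(OCc4ccccc4)cc3O2)cc1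
F6 | step 3 | racemic 3-[4-(benzyloxy)-2-(methoxymethoxy)phenyl]-1-[4-(benzyloxy)phenyl]-3-(4,4,5,5-tetramethyl-1,3,2-dioxaborolan-2-yl)propan-1-one | O=C(CC(B1OC(C)(C)C(C)(C)O1)c1ccc(OCc2ccccc2)cc1OCOC)c1ccc(OCc2ccccc2)cc1
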